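Readings and results are calculated with constants of no real substance.

If oak, ash and cedar were to end alike, within 1.5 percentage points, the hours that a feed changes would have to be worth less target than that margin, and the earlier runs put a price on those hours.

| setting | south | west | south-east | oak | ash | cedar |
|---|---|---|---|---|---|---|
| substrate | 0.10 M | 0.067 M | 0.15 M | 0.10 M | 0.10 M | 0.10 M (fed, over 1.5 h) |
| partner | 0.80 equiv | 0.80 equiv | 0.80 equiv | 0.800 equiv | 0.800 equiv (fed, over 1.5 h) | 0.800 equiv |
| remark | run made earlier | run made earlier | run made earlier | everything together at the start | all else is in the flask from the start; the feed brings no volume worth counting | all else is in the flask from the start; the feed brings no volume worth counting |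
| time |  |  |  | 2.5 h | 2.5 h | 2.5 h |

south run (percent of the substrate charged)

| time / min | target / % | substrate / % |
|---|---|---|
| 5.00 | 2 | 93 |
| 15.0 | 4 | 82 |
| 25.0 | 10 | 76 |
| 40.0 | 7 | 69 |
| 50.0 | 12 | 66 |
| 80.0 | 15 | 63 |
| 90.0 | 15 | 63 |

west run (percent of the substrate charged)

| time / h | target / % | substrate / % |
|---|---|---|
| 0.417 | 10 | 80 |
| 0.833 | 13 | 72 |
| 1.33 | 17 | 66 |
| 1.50 | 22 | 67 |
| 2.00 | 24 | 60 |
| 2.50 | 31 | 58 |
| 3.00 | 32 | 56 |

south-east run (percent of the substrate charged)

| time / h | target / % | substrate / % |
|---|---|---|
| 0.417 | 7 | 69 |
| 0.833 | 10 | 60 |
| 1.33 | 15 | 58 |
| 1.50 | 17 | 59 |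
| 2.00 | 19 | 55 |
| 2.50 | 28 | 51 |
| 3.00 | 31 | 48 |

(standard deviation of a reading: 2 percentage points)

- what is said of target includes idle adduct
- the earlier runs were read with a standard deviation of 2 percentage points
- steps under discussion: tautomer -> decomposed reagent; partner + tautomer -> target; substrate <-> tautomer; partner + target <-> idle adduct; substrate + partner <-> isomer of the product

- the flask that comes out highest in amount of target, in percent of the substrate charged, or "all alike" when all lie within 1.5 percentage points (oak / ash / cedar / all alike)
- target at the end, in percent of the substrate charged, oak
- target at the end, in percent of the substrate charged, ash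
- target at the end, in percent of the substrate charged, cedar

Target in the west and south-east runs grows much like the output of a first-order step, with tautomerisation of substrate read as the rate-limiting step. The last target reading, divided by its time and by the mean of the first and last substrate readings, gives 0.157 h⁻¹ in west and 0.177 h⁻¹ in south-east. Their mean, 0.167 h⁻¹, is κ, the target made per hour per unit of substrate standing in the flask.

Over 1.5 h, the cedar feed keeps on average half of the substrate charge out of the flask. With 63% standing, as at the last south reading, my reckoning prices that loss at 7.9 points, more than the margin. The ash feed likewise keeps on average half of the partner charge out of the flask. At its last reading the south run has 22.0% of the charge that is neither substrate nor target; if half of that stays substrate over the feed, my reckoning credits ash with 2.8 points over oak, also above the margin.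

The forecast names ash, with oak 28%, ash 30.5% and cedar 19%: “Cedar holds little substrate in the flask early, so it loses tautomerisation time”. Its gap between oak and cedar, 9 points, is wider than mine.

The flasks give ash highest at 30.4%, oak 27.6% and cedar 20.1%.

    tautomer → decomposed reagent (k = 0.00300 min⁻¹)
    partner + tautomer → target (k = 350 M⁻¹ min⁻¹)
    substrate ⇌ tautomer (K = 0.0760, k = 0.00280 min⁻¹)
    partner + target ⇌ idle adduct, settled at all times (K = 8.90 M⁻¹)
    substrate + partner ⇌ isomer of the product (K = 8.50 M⁻¹, k = 0.180 M⁻¹ min⁻¹)

Ash holds 0.0192% of decomposed reagent at 2.50 h, against a lead over oak of 2.8 points. Cedar's substrate stands at 70.6% at the end of the feed and at 59.4% at 2.50 h; taken as straight lines from zero, these give a substrate fraction integrated over time of 1.18 h, and κ turns that into 19.7% target. Read at 6.0 h, cedar has 42.4% substrate, and κ gives 51.3% target, where that flask holds 49.7%.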